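**Strategy.** The cyclohexene is disconnected at C4–C5 (CH2 to the quaternary ring carbon) and at C1–C2 (carbinol carbon to the methyl-bearing alkene carbon), releasing a CH2–CH=C(CH3) unit as a 1,3-dianion. The route exploits the cis 1,3-relation between the C1 oxygen and the cyclopentyl group on C5, with the exocyclic C=CH2 close by: iodolactonisation ties that oxygen to the methylidene-bearing carbon in a bicyclic lactol. In one Lewis-acid operation 1,3-bis(trimethylsilyl)but-2-ene allylates the oxocarbenium carbon and then traps the tertiary C5 cation, forming both bonds and a bridged ether that zinc later opens to C=CH2 and the C1 alcohol.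

Key step: step 9

Remark on locants: C1–C6 are the cyclohexene atoms of the target (C1 = carbinol carbon, C2 = C–CH3, C3 = =CH, C4 and C6 = CH2, C5 = quaternary carbon).

Remark on stereochemistry: the carbinol carbon made in step 5 and the anomeric carbon made in step 7 are carried as mixtures (drawn without descriptors) because both become planar cations in step 9. In step 1 the antipode of the catalyst that gives the S ester is to be used; its sense is not assigned here.

**Step 1**
Reactants: 1 tert-butyl 2-oxocyclopentane-1-carboxylate
Product: 2 tert-butyl (1S)-1-methyl-2-oxocyclopentane-1-carboxylate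
Conditions: MeI, CsOH·H2O, Maruoka-type N-spiro binaphthyl ammonium bromide (1 mol %), toluene, −40 °C
Reagents that add atoms: iodomethane, CI
Why: Chiral phase-transfer alkylation of a cyclic β-keto ester, in which the ion pair with the C2-symmetric ammonium cation shields one enolate face and sets the quaternary centre (S), the only stereocentre the rest of the route relays.

**Step 2**
Reactants: 2 tert-butyl (1S)-1-methyl-2-oxocyclopentane-1-carboxylate
Product: 3 tert-butyl (1S)-1-methyl-2-methylidenecyclopentane-1-carboxylate
Conditions: Ph3PCH3Br, KOtBu, THF, 0 °C → reflux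
Reagents that add atoms: methyltriphenylphosphonium bromide, C[P+](c1ccccc1)(c1ccccc1)c1ccccc1.[Br-]
Why: Wittig methylenation of a ketone that cannot enolise toward the quaternary carbon, so the stereocentre is untouched.

**Step 3**
Reactants: 3 tert-butyl (1S)-1-methyl-2-methylidenecyclopentane-1-carboxylate
Product: 5 (1S)-1-methyl-2-methylidenecyclopentane-1-carboxylic acid, via trimethylsilyl ester 4 (not isolated)
Conditions: TMSOTf, 2,6-lutidine, CH2Cl2, 0 °C → rt; aqueous work-up
Reagents that add atoms: none
Why: Silyl triflate-mediated cleavage of a tert-butyl ester (E1 loss of isobutene) under non-protic conditions that should spare the 1,1-disubstituted alkene.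

**Step 4**
Reactants: 5 (1S)-1-methyl-2-methylidenecyclopentane-1-carboxylic acid
Product: 6 1-[(1S)-1-methyl-2-methylidenecyclopentyl]ethan-1-one
Conditions: MeLi (2.2 equiv), Et2O, 0 °C → rt; aq. NH4Cl
Reagents that add atoms: methyllithium, [Li]C
Why: Addition of methyllithium to the lithium carboxylate gives a stable geminal dialkoxide that releases the methyl ketone only on work-up, so over-addition is avoided.

**Step 5**
Reactants: 6 1-[(1S)-1-methyl-2-methylidenecyclopentyl]ethan-1-one
Product: 7 methyl 3-hydroxy-3-[(1S)-1-methyl-2-methylidenecyclopentyl]butanoate (both C3 epimers)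
Conditions: LDA, MeOAc, THF, −78 °C; then 6, −78 °C; AcOH quench
Reagents that add atoms: methyl acetate, COC(C)=O
Why: Aldol addition of a lithium ester enolate to a methyl ketone at low temperature; the new carbinol centre is not controlled because it is erased in step 9.

**Step 6**
Reactants: 7 methyl 3-hydroxy-3-[(1S)-1-methyl-2-methylidenecyclopentyl]butanoate
Product: 9 (4aR,7aR)-4-hydroxy-7a-(iodomethyl)-4,4a-dimethylhexahydrocyclopenta[b]pyran-2(3H)-one (cis-fused, C4 epimers), via hydroxy carboxylate 8 (not isolated)
Conditions: LiOH, THF/H2O, rt; then NaHCO3, I2, KI, 0 °C, dark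
Reagents that add atoms: lithium hydroxide, [Li+].[OH-]; iodine, II
Why: Saponification then 6-exo-trig iodolactonisation with Markovnikov delivery of the carboxylate oxygen to the methylidene-bearing ring carbon; the short tether forces attack on the side-chain face, which gives the cis-fused ring junction.

**Step 7**
Reactants: 9 iodolactone
Product: 10 (4aR,7aR)-7a-(iodomethyl)-4,4a-dimethyloctahydrocyclopenta[b]pyran-2,4-diol (lactol, anomers and C4 epimers)
Conditions: DIBAL-H (2.2 equiv), CH2Cl2, −78 °C; Rochelle salt
Reagents that add atoms: none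
Why: Partial reduction of a δ-lactone to the lactol via a tetrahedral aluminium alkoxide that is stable at −78 °C; the primary iodide and the tertiary alcohol are inert.

**Step 8**
Reactants: 11 1-(trimethylsilyl)ethan-1-one (acetyltrimethylsilane); 12 (iodomethyl)trimethylsilane
Product: 14 trimethyl[3-(trimethylsilyl)but-2-en-1-yl]silane (E/Z mixture), via phosphonium iodide 13 (not isolated)
Conditions: Ph3PCH3Br (2 equiv), n-BuLi (2 equiv), THF, 0 °C; 12, rt; then 11, rt → 50 °C
Reagents that add atoms: methyltriphenylphosphonium bromide, C[P+](c1ccccc1)(c1ccccc1)c1ccccc1.[Br-]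
Why: Seyferth–Fleming one-pot allylsilane synthesis, in which the ylide is alkylated by 12, transylidation gives the β-silyl ylide, and this undergoes a Wittig reaction with the acylsilane.

**Step 9**
Reactants: 10 lactol; 14 trimethyl[3-(trimethylsilyl)but-2-en-1-yl]silane
Product: 16 (1S,3R,4R,5S)-3-(iodomethyl)-4,5,8-trimethyl-3,4-(propane-1,3-diyl)-2-oxabicyclo[3.3.1]non-7-ene (bridged tricyclic iodo ether; cyclopentane anti to the C6–C8 bridge), via allylsilane C-glycoside 15 (not isolated)
Conditions: BF3·OEt2 (3 equiv), 14 (1.5 equiv), 4 Å MS, CH2Cl2, −78 → 0 °C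
Reagents that add atoms: none
Why: Proposed new method: BF3 first ionises the lactol to the cyclic oxocarbenium ion, which 14 attacks through its methyl-bearing carbon (Hosomi–Sakurai C-glycosylation) to give the new allylsilane 15; BF3 then ionises the tertiary carbinol and the terminal CH2 of 15 captures the cation with loss of the second silyl group, so that 14 acts as a CH2–CH=C(CH3) 1,3-dianion; the closest known reaction types are the Sakurai allylation of lactols and the BF3-mediated allylation of tertiary alcohols, fused here into one annulation. The carbocycle closes in a 6-endo mode at the allylsilane alkene, and the double bond falls between C2 and C3 because silicon leaves from C2. C1 is set by axial attack on the oxocarbenium ion from the convex face of the cis-fused oxabicycle (anti to the cyclopentane CH2 groups), and C5 is then fixed by geometry, because a three-atom bridge can span C1 and C5 of the oxane only in a cis-diaxial sense; both carbinol epimers and both anomers converge through planar cations. The step needs attack on that face and cyclisation faster than Peterson-type loss of silicon or a 1,2-shift in the tertiary cation; the pre-organised 1,3-diaxial allylsilane and the low temperature are meant to secure this, and the epimeric adduct could close only by forcing the cyclopentane into the bicyclo[3.3.1] cavity.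

**Step 10**
Reactants: 16 bridged tricyclic iodo ether
Product: 17 (1S,5S)-2,5-dimethyl-5-[(1S)-1-methyl-2-methylidenecyclopentyl]cyclohex-2-en-1-ol
Conditions: Zn dust, NH4Cl, EtOH, 70 °C
Reagents that add atoms: none
Why: Zinc-mediated reductive β-elimination of a β-iodo ether (Boord/Vasella type) regenerates the exocyclic methylidene and frees the C1 oxygen without touching any stereocentre.

**Step 11**
Reactants: 18 caffeic acid, (2E)-3-(3,4-dihydroxyphenyl)prop-2-enoic acid
Product: 20 (2E)-3-[3,4-bis(tert-butyldimethylsilyloxy)phenyl]prop-2-enoic acid, via tris-silylated caffeate 19 (not isolated)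
Conditions: TBSCl (3.3 equiv), imidazole, DMF, rt; then AcOH/THF/H2O, rt
Reagents that add atoms: tert-butyldimethylsilyl chloride, CC(C)(C)[Si](C)(C)Cl
Why: Exhaustive silylation followed by selective hydrolysis of the labile silyl ester, which leaves the two aryl silyl ethers in place.

**Step 12**
Reactants: 17 allylic alcohol; 20 bis-silylated caffeic acid
Product: 21 (1S,5S)-2,5-dimethyl-5-[(1S)-1-methyl-2-methylidenecyclopentyl]cyclohex-2-en-1-yl (2E)-3-[3,4-bis(tert-butyldimethylsilyloxy)phenyl]prop-2-enoate
Conditions: DCC, DMAP, CH2Cl2, 0 °C → rt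
Reagents that add atoms: none
Why: Steglich esterification acylates the alcohol oxygen, so the C1–O bond and its configuration are retained.

**Step 13**
Reactants: 21 bis-silylated ester
Product: 22 (1S,5S)-2,5-dimethyl-5-[(1S)-1-methyl-2-methylidenecyclopentyl]cyclohex-2-en-1-yl (2E)-3-(3,4-dihydroxyphenyl)prop-2-enoate (target)
Conditions: TBAF, AcOH, THF, 0 °C
Reagents that add atoms: none
Why: Fluoride cleavage of aryl silyl ethers, buffered with acetic acid so that the allylic cinnamate ester and the catechol are not exposed to free phenoxide.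

**Compound list**

1 | tert-butyl 2-oxocyclopentane-1-carboxylate | CC(C)(C)OC(=O)C1CCCC1=O | starting material
2 | tert-butyl (1S)-1-methyl-2-oxocyclopentane-1-carboxylate | O=C1CCC[C@]1(C)C(=O)OC(C)(C)C | intermediate
3 | tert-butyl (1S)-1-methyl-2-methylidenecyclopentane-1-carboxylate | C=C1CCC[C@]1(C)C(=O)OC(C)(C)C | intermediate
4 | trimethylsilyl (1S)-1-methyl-2-methylidenecyclopentane-1-carboxylate (not isolated) | C=C1CCC[C@]1(C)C(=O)O[Si](C)(C)C | intermediate
5 | (1S)-1-methyl-2-methylidenecyclopentane-1-carboxylic acid | C=C1CCC[C@]1(C)C(=O)O | intermediate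
6 | 1-[(1S)-1-methyl-2-methylidenecyclopentyl]ethan-1-one | C=C1CCC[C@]1(C)C(C)=O | intermediate
7 | methyl 3-hydroxy-3-[(1S)-1-methyl-2-methylidenecyclopentyl]butanoate (C3 epimers) | C=C1CCC[C@]1(C)C(C)(O)CC(=O)OC | intermediate
8 | lithium 3-hydroxy-3-[(1S)-1-methyl-2-methylidenecyclopentyl]butanoate (not isolated) | [Li+].C=C1CCC[C@]1(C)C(C)(O)CC(=O)[O-] | intermediate
9 | (4aR,7aR)-4-hydroxy-7a-(iodomethyl)-4,4a-dimethylhexahydrocyclopenta[b]pyran-2(3H)-one (cis-fused, C4 epimers) | O=C1CC(C)(O)[C@@]2(C)CCC[C@@]2(CI)O1 | intermediate
10 | (4aR,7aR)-7a-(iodomethyl)-4,4a-dimethyloctahydrocyclopenta[b]pyran-2,4-diol (anomers, C4 epimers) | OC1CC(C)(O)[C@@]2(C)CCC[C@@]2(CI)O1 | intermediate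
11 | 1-(trimethylsilyl)ethan-1-one | CC(=O)[Si](C)(C)C | starting material
12 | (iodomethyl)trimethylsilane | C[Si](C)(C)CI | starting material
13 | triphenyl[2-(trimethylsilyl)ethyl]phosphonium iodide (not isolated) | C[Si](C)(C)CC[P+](c1ccccc1)(c1ccccc1)c1ccccc1.[I-] | intermediate
14 | trimethyl[3-(trimethylsilyl)but-2-en-1-yl]silane (E/Z) | C[Si](C)(C)CC=C(C)[Si](C)(C)C | intermediate
15 | allylsilane C-glycoside: (2S,4aR,7aR)-7a-(iodomethyl)-4,4a-dimethyl-2-[2-(trimethylsilyl)but-3-en-2-yl]octahydrocyclopenta[b]pyran-4-ol (not isolated; epimers at C4 and at the silyl-bearing carbon) | C=CC(C)([Si](C)(C)C)[C@@H]1CC(C)(O)[C@@]2(C)CCC[C@@]2(CI)O1 | intermediate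
16 | (1S,3R,4R,5S)-3-(iodomethyl)-4,5,8-trimethyl-3,4-(propane-1,3-diyl)-2-oxabicyclo[3.3.1]non-7-ene | CC1=CC[C@@]2(C)C[C@@H]1O[C@]3(CI)CCC[C@]23C | intermediate
17 | (1S,5S)-2,5-dimethyl-5-[(1S)-1-methyl-2-methylidenecyclopentyl]cyclohex-2-en-1-ol | C=C1CCC[C@]1(C)[C@@]1(C)CC=C(C)[C@@H](O)C1 | intermediate
18 | caffeic acid | OC(=O)/C=C/c1ccc(O)c(O)c1 | starting material
19 | tert-butyldimethylsilyl (2E)-3-[3,4-bis(tert-butyldimethylsilyloxy)phenyl]prop-2-enoate (not isolated) | CC(C)(C)[Si](C)(C)OC(=O)/C=C/c1ccc(O[Si](C)(C)C(C)(C)C)c(O[Si](C)(C)C(C)(C)C)c1 | intermediate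
20 | (2E)-3-[3,4-bis(tert-butyldimethylsilyloxy)phenyl]prop-2-enoic acid | OC(=O)/C=C/c1ccc(O[Si](C)(C)C(C)(C)C)c(O[Si](C)(C)C(C)(C)C)c1 | intermediate
21 | (1S,5S)-2,5-dimethyl-5-[(1S)-1-methyl-2-methylidenecyclopentyl]cyclohex-2-en-1-yl (2E)-3-[3,4-bis(tert-butyldimethylsilyloxy)phenyl]prop-2-enoate | C=C1CCC[C@]1(C)[C@@]1(C)CC=C(C)[C@@H](OC(=O)/C=C/c2ccc(O[Si](C)(C)C(C)(C)C)c(O[Si](C)(C)C(C)(C)C)c2)C1 | intermediate
22 | (1S,5S)-2,5-dimethyl-5-[(1S)-1-methyl-2-methylidenecyclopentyl]cyclohex-2-en-1-yl (2E)-3-(3,4-dihydroxyphenyl)prop-2-enoate | C=C1CCC[C@]1(C)[C@@]1(C)CC=C(C)[C@@H](OC(=O)/C=C/c2ccc(O)c(O)c2)C1 | target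

**Step count.** Total: 13 steps. Longest linear sequence: 11 steps (1–7, 9, 10, 12, 13).

**Steps most likely to fail**

Step 9 (proposed new method). Three things may go wrong: the β-silyl ether in 15 may lose silicon together with the ring oxygen (Peterson-type elimination) before the tertiary carbinol ionises; the tertiary cation next to the quaternary carbon may undergo a 1,2-shift or E1 loss; and the first allylation may take place on the concave face. The last point is the least secure: the convex face also carries the angular methyl and the iodomethyl group, so the facial preference is an expectation, not an established bias. The fallback uses known reactions and sets out from 10. BF3-mediated addition of potassium isopropenyltrifluoroborate to the lactol-derived oxocarbenium ion should give the isopropenyl C-glycoside F1. BF3-mediated allylation of its tertiary alcohol with allyltrimethylsilane should give the diene F2. Ring-closing metathesis (Grubbs second-generation catalyst, CH2Cl2, 40 °C) between the isopropenyl and allyl groups, which only the cis-diaxial diene can undergo, should then close the cyclohexene and return to the route at 16.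

Step 1. The ion pair may discriminate poorly between the enolate faces with so small an electrophile, and O-methylation may compete. The fallback sets out from 1: methylation without a chiral catalyst (MeI, K2CO3, acetone) gives the racemic keto ester F3. A ketoreductase (or baker's yeast) kinetic resolution then reduces the R ketone to the hydroxy ester F4, which is separated, and leaves the S ketone, returning to the route at 2.

Step 5. The ester enolate may deprotonate the methyl ketone instead of adding to it, and the tertiary aldolate may revert (retro-aldol) during quench or during the saponification of step 6. The fallback sets out from 6: addition of vinylmagnesium bromide (CeCl3, THF, −78 °C) gives the tertiary allylic alcohol F5. Hydroboration with disiamylborane, selective for the monosubstituted alkene over the hindered 1,1-disubstituted one, then H2O2/NaOH gives the diol F6. TEMPO/NaOCl/NaClO2 oxidation of the primary alcohol gives the hydroxy acid, taken up as its lithium salt, returning to the route at 8.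

**Further compounds**

F1 | step 9 | (2S,4aR,7aR)-7a-(iodomethyl)-4,4a-dimethyl-2-(prop-1-en-2-yl)octahydrocyclopenta[b]pyran-4-ol (C4 epimers) | C=C(C)[C@@H]1CC(C)(O)[C@@]2(C)CCC[C@@]2(CI)O1
F2 | step 9 | (2S,4S,4aR,7aR)-7a-(iodomethyl)-4,4a-dimethyl-4-(prop-2-en-1-yl)-2-(prop-1-en-2-yl)octahydrocyclopenta[b]pyran | C=C(C)[C@@H]1C[C@](C)(CC=C)[C@@]2(C)CCC[C@@]2(CI)O1
F3 | step 1 | racemic tert-butyl 1-methyl-2-oxocyclopentane-1-carboxylate | CC1(CCCC1=O)C(=O)OC(C)(C)C
F4 | step 1 | tert-butyl (1R,2S)-2-hydroxy-1-methylcyclopentane-1-carboxylate | O[C@H]1CCC[C@@]1(C)C(=O)OC(C)(C)C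
F5 | step 5 | 2-[(1S)-1-methyl-2-methylidenecyclopentyl]but-3-en-2-ol (C2 epimers) | C=C1CCC[C@]1(C)C(C)(O)C=C
F6 | step 5 | 3-[(1S)-1-methyl-2-methylidenecyclopentyl]butane-1,3-diol (C3 epimers) | C=C1CCC[C@]1(C)C(C)(O)CCO
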